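**Retrosynthetic overview**

1. Feature: the bonds C1–C7 and C1'–C7' each tie an arene carbon to a CH2 one carbon away from a stereocentre (C8, C8'). Ring A (3-methoxy-4,5-dihydroxyphenyl) is ring B (4-hydroxy-3,5-dimethoxyphenyl) lacking one O-methyl, so the skeleton is latently C2-symmetric.
2. Last disconnection: target 17 ⇒ bis-syringyl diphenol 15 (one of four equivalent OMe groups removed oxidatively) ⇒ dibenzyl ether 14.
3. Key disconnection: both aryl–CH2 bonds of 14 are cut together ⇒ two molecules of aryl iodide 12 plus the bis(N-hydroxyphthalimide) ester 8 of (3R,4R)-3,4-dimethyladipic acid.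
4. 8 ⇒ diacid 6 ⇒ (4R,5R)-4,5-dimethylcyclohexene 4 ⇒ resolved trans-cyclohexene diacid 1 (source of C8 and C8'); 12 ⇒ syringol 9.
5. Rings: none is formed. Both arene rings come intact from syringol, and the cyclohexene ring of 1 is opened in step 4.

Key step: step 8

Assumption: diacid 1 is bought in resolved (1R,2R) form (otherwise it is obtained by amine-salt resolution of the commercial racemic trans-diacid). Its two carboxyl-bearing carbons become C8 and C8' without any change of spatial arrangement. Lignan numbering is used: C7/C7' benzylic CH2, C8/C8' methines, C9/C9' methyls.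

**Route**

Step 1
Reactants: 1 (1R,2R)-cyclohex-4-ene-1,2-dicarboxylic acid
Product: 2 [(1R,2R)-cyclohex-4-ene-1,2-diyl]dimethanol
Conditions: LiAlH4 (excess), THF, 0 °C → reflux; H2O, aq. NaOH work-up
Reagents that add atoms: none
Why: LiAlH4 reduction of carboxylic acids to primary alcohols leaves the isolated alkene alone, and the stereocentres are spectators whose trans arrangement is also the stable one, so the (1R,2R) configuration should be carried over intact.

Step 2
Reactants: 2 [(1R,2R)-cyclohex-4-ene-1,2-diyl]dimethanol
Product: 3 [(1R,2R)-cyclohex-4-ene-1,2-diyl]bis(methylene) dimethanesulfonate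
Conditions: MsCl (2.4 equiv), Et3N, CH2Cl2, 0 °C
Reagents that add atoms: methanesulfonyl chloride, CS(=O)(=O)Cl
Why: Mesylation of two unhindered primary alcohols is fast at 0 °C and involves neither the alkene nor the stereocentres.

Step 3
Reactants: 3 [(1R,2R)-cyclohex-4-ene-1,2-diyl]bis(methylene) dimethanesulfonate
Product: 4 (4R,5R)-4,5-dimethylcyclohex-1-ene
Conditions: LiAlH4 (excess), THF, 0 °C → reflux; H2O, aq. NaOH quench; pentane extraction; distillation through a short column (volatile hydrocarbon, never concentrated to dryness)
Reagents that add atoms: none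
Why: SN2 displacement of primary sulfonates by hydride (LiAlH4 reduction of alkyl mesylates) should turn both CH2OMs groups into the C9/C9' methyl groups, with the adjacent stereocentres untouched, so the trans-(4R,5R) dimethyl array is fixed here.

Step 4
Reactants: 4 (4R,5R)-4,5-dimethylcyclohex-1-ene
Product: 6 (3R,4R)-3,4-dimethylhexanedioic acid, via (3R,4R)-3,4-dimethylhexanedial 5 (not isolated)
Conditions: RuCl3·xH2O (2 mol %), NaIO4 (4.2 equiv), MeCN/EtOAc/H2O, 0 °C → rt
Reagents that add atoms: sodium periodate, [Na+].[O-]I(=O)(=O)=O; water, O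
Why: Ruthenium tetroxide generated in situ (Sharpless oxidative cleavage) should cut the ring alkene through the dialdehyde to the diacid, so that the former ring CH2 groups become the CH2CO2H arms and the stereocentres, now β to the carboxyl groups, cannot epimerise.

Step 5
Reactants: 6 (3R,4R)-3,4-dimethylhexanedioic acid; 7 N-hydroxyphthalimide (2.2 equiv)
Product: 8 bis(1,3-dioxoisoindolin-2-yl) (3R,4R)-3,4-dimethylhexanedioate
Conditions: N,N'-diisopropylcarbodiimide (2.2 equiv), DMAP (cat.), CH2Cl2, rt
Reagents that add atoms: none
Why: Carbodiimide-mediated (Steglich-type) esterification of both carboxyl groups should give the bis redox-active ester, and any cyclic anhydride formed in passing is reopened by the N-hydroxy nucleophile and activated again.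

Step 6
Reactants: 9 2,6-dimethoxyphenol (syringol)
Product: 10 4-iodo-2,6-dimethoxyphenol
Conditions: N-iodosuccinimide (1.05 equiv), TsOH·H2O (cat.), MeCN, 0 °C → rt, dark
Reagents that add atoms: N-iodosuccinimide, O=C1CCC(=O)N1I
Why: Electrophilic aromatic iodination is directed by the free hydroxyl group, the strongest donor, and with both ortho positions occupied by methoxy groups iodine should enter para to OH.

Step 7
Reactants: 10 4-iodo-2,6-dimethoxyphenol; 11 benzyl bromide
Product: 12 2-(benzyloxy)-5-iodo-1,3-dimethoxybenzene
Conditions: K2CO3, DMF, rt → 50 °C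
Reagents that add atoms: none
Why: Williamson etherification of the phenoxide installs a benzyl group that tolerates reductive nickel electrocatalysis and is later removed by neutral hydrogenolysis.

Step 8
Reactants: 8 bis(1,3-dioxoisoindolin-2-yl) (3R,4R)-3,4-dimethylhexanedioate (1 equiv); 12 2-(benzyloxy)-5-iodo-1,3-dimethoxybenzene (two molecules react; 4 equiv used)
Product: 14 (2R,3R)-1,4-bis(4-benzyloxy-3,5-dimethoxyphenyl)-2,3-dimethylbutane, via mono-arylated redox-active ester 13 (not isolated)
Conditions: NiCl2·6H2O (40 mol %), 2,2'-bipyridine (40 mol %), AgNO3 (0.6 equiv), LiCl, NMP, Mg anode / reticulated vitreous carbon cathode, undivided cell, constant current (about 6 F per mol of 8), rt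
Reagents that add atoms: none
Why: Cathodic reduction converts the divalent nickel bipyridine salt into low-valent (zerovalent or monovalent) nickel, which adds oxidatively to the C–I bond of 12 to give a divalent arylnickel iodide, while single-electron transfer to each N-acyloxyphthalimide (at the silver-coated cathode or from low-valent nickel) expels phthalimide anion and CO2 and leaves a primary alkyl radical at C7, later at C7'. The arylnickel species traps this radical as a trivalent aryl(alkyl)nickel that eliminates reductively, forming C1–C7 and then, through mono-ester 13, C1'–C7', after which the monovalent nickel is reduced again at the cathode while the Mg anode is consumed. The closest known reaction type is the nickel-catalysed, electrochemically driven decarboxylative cross-electrophile coupling of primary alkyl N-hydroxyphthalimide esters with aryl iodides, here run at both ends of one diester. No ring is closed and no stereocentre is created; C8 and C8' sit one carbon away from the radical centres, never carry spin and so should keep their configuration. The selectivity needed is cross-coupling over hydrogen-atom abstraction, β-hydride elimination and radical dimerisation, at two sites in succession. The excess of the cheap iodide 12 keeps arylnickel available for the unhindered primary radicals, and because the two ester groups of 8 are homotopic no differentiation is needed and 13 reacts just as 8 does.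

Step 9
Reactants: 14 (2R,3R)-1,4-bis(4-benzyloxy-3,5-dimethoxyphenyl)-2,3-dimethylbutane
Product: 15 4,4'-[(2R,3R)-2,3-dimethylbutane-1,4-diyl]bis(2,6-dimethoxyphenol)
Conditions: H2 (1 atm), Pd/C (10% palladium on carbon), EtOAc/MeOH, rt
Reagents that add atoms: none
Why: Palladium-catalysed hydrogenolysis of benzyl aryl ethers should free both phenols cleanly, since the molecule holds no alkene, halide or other reducible group.

Step 10
Reactants: 15 4,4'-[(2R,3R)-2,3-dimethylbutane-1,4-diyl]bis(2,6-dimethoxyphenol)
Product: 17 sauriol B, 5-[(2R,3R)-4-(4-hydroxy-3,5-dimethoxyphenyl)-2,3-dimethylbutyl]-3-methoxybenzene-1,2-diol, via 3-methoxy-ortho-quinone 16 (not isolated)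
Conditions: NaIO4 (0.9 equiv, added slowly), THF/H2O/AcOH, 0 °C, a few minutes; then aq. Na2S2O4 (excess), 0 °C → rt, under argon; recovered 15 is recycled
Reagents that add atoms: sodium periodate, [Na+].[O-]I(=O)(=O)=O; water, O
Why: Periodate oxidation of a 2-methoxyphenol (Adler-type oxidative O-demethylation) should convert one syringyl ring into the 3-methoxy-ortho-quinone with loss of methanol, and dithionite reduces it to the catechol in the same flask; each ring can lose only one methyl and all four methoxy groups of 15 are equivalent, so the only issue is one ring against two, which is statistical and is handled by a slight deficit of oxidant and recycling of 15.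

**Compound list**

1 | (1R,2R)-cyclohex-4-ene-1,2-dicarboxylic acid | C1=CC[C@@H](C(=O)O)[C@H](C(=O)O)C1 | starting material
2 | [(1R,2R)-cyclohex-4-ene-1,2-diyl]dimethanol | C1=CC[C@@H](CO)[C@H](CO)C1 | intermediate
3 | [(1R,2R)-cyclohex-4-ene-1,2-diyl]bis(methylene) dimethanesulfonate | C1=CC[C@@H](COS(C)(=O)=O)[C@H](COS(C)(=O)=O)C1 | intermediate
4 | (4R,5R)-4,5-dimethylcyclohex-1-ene | C1=CC[C@@H](C)[C@H](C)C1 | intermediate
5 | (3R,4R)-3,4-dimethylhexanedial | O=CC[C@@H](C)[C@H](C)CC=O | intermediate
6 | (3R,4R)-3,4-dimethylhexanedioic acid | OC(=O)C[C@@H](C)[C@H](C)CC(=O)O | intermediate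
7 | N-hydroxyphthalimide | ON1C(=O)c2ccccc2C1=O | starting material
8 | bis(1,3-dioxoisoindolin-2-yl) (3R,4R)-3,4-dimethylhexanedioate | O=C(C[C@@H](C)[C@H](C)CC(=O)ON1C(=O)c2ccccc2C1=O)ON1C(=O)c2ccccc2C1=O | intermediate
9 | 2,6-dimethoxyphenol (syringol) | COc1cccc(OC)c1O | starting material
10 | 4-iodo-2,6-dimethoxyphenol | COc1cc(I)cc(OC)c1O | intermediate
11 | benzyl bromide | BrCc1ccccc1 | starting material
12 | 2-(benzyloxy)-5-iodo-1,3-dimethoxybenzene | COc1cc(I)cc(OC)c1OCc1ccccc1 | intermediate
13 | 1,3-dioxoisoindolin-2-yl (3R,4R)-5-(4-benzyloxy-3,5-dimethoxyphenyl)-3,4-dimethylpentanoate | O=C(C[C@@H](C)[C@H](C)Cc1cc(OC)c(OCc2ccccc2)c(OC)c1)ON1C(=O)c2ccccc2C1=O | intermediate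
14 | (2R,3R)-1,4-bis(4-benzyloxy-3,5-dimethoxyphenyl)-2,3-dimethylbutane | COc1cc(C[C@@H](C)[C@H](C)Cc2cc(OC)c(OCc3ccccc3)c(OC)c2)cc(OC)c1OCc1ccccc1 | intermediate
15 | 4,4'-[(2R,3R)-2,3-dimethylbutane-1,4-diyl]bis(2,6-dimethoxyphenol) | COc1cc(C[C@@H](C)[C@H](C)Cc2cc(OC)c(O)c(OC)c2)cc(OC)c1O | intermediate
16 | 5-[(2R,3R)-4-(4-hydroxy-3,5-dimethoxyphenyl)-2,3-dimethylbutyl]-3-methoxycyclohexa-3,5-diene-1,2-dione | COC1=CC(C[C@@H](C)[C@H](C)Cc2cc(OC)c(O)c(OC)c2)=CC(=O)C1=O | intermediate
17 | sauriol B, 5-[(2R,3R)-4-(4-hydroxy-3,5-dimethoxyphenyl)-2,3-dimethylbutyl]-3-methoxybenzene-1,2-diol | COc1cc(C[C@@H](C)[C@H](C)Cc2cc(OC)c(O)c(OC)c2)cc(O)c1O | target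

**Step count**

Total steps: 10. Longest linear sequence: 8 steps (steps 1, 2, 3, 4, 5, 8, 9, 10); steps 6 and 7 form the two-step arene branch.

**Steps most likely to fail**

Step 8. The primary radicals may be lost before nickel captures them (hydrogen-atom abstraction from solvent, β-hydride elimination at nickel, dimerisation), or the sequence may stall after the first coupling. A failure at either end costs the whole molecule, and activation of both ends at one metal centre could close a four-membered ring.

The fallback sets out from 8 and returns at 14. Irradiation of 8 with blue light in the presence of LiI and catalytic PPh3 (photochemical iododecarboxylation of N-hydroxyphthalimide esters) should give (2S,3S)-1,4-diiodo-2,3-dimethylbutane F1. The spatial arrangement is unchanged; the descriptor changes only because CH2I outranks the neighbouring methine. Zinc dust activated with LiCl in THF inserts into both C–I bonds to give [(2S,3S)-2,3-dimethylbutane-1,4-diyl]bis(iodozinc) F2. A double Negishi coupling of F2 with 12 (Pd(OAc)2, SPhos, THF, rt → 50 °C) then gives 14.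

Step 10. Both rings of a molecule may be oxidised, a purely statistical loss. The ortho-quinone may also decay before it is reduced, by tautomerising to a quinone methide or by redox exchange with the still-free phenol ring.

The fallback sets out from 15 and returns at 17. Treating 15 with one equivalent of benzyl bromide 11 and K2CO3 in DMF should give the mono-benzyl ether 4-[(2R,3R)-4-(4-benzyloxy-3,5-dimethoxyphenyl)-2,3-dimethylbutyl]-2,6-dimethoxyphenol F3. It is separated from unreacted 15 and from 14, both of which re-enter the route. Only the ring with a free hydroxyl can form the aryl periodate, so F3 can be driven to completion with a small excess of NaIO4 to the ortho-quinone 5-[(2R,3R)-4-(4-benzyloxy-3,5-dimethoxyphenyl)-2,3-dimethylbutyl]-3-methoxycyclohexa-3,5-diene-1,2-dione F4. Reduction in the same flask with Na2S2O4 gives 5-[(2R,3R)-4-(4-benzyloxy-3,5-dimethoxyphenyl)-2,3-dimethylbutyl]-3-methoxybenzene-1,2-diol F5. Hydrogenolysis (H2, Pd/C, EtOAc/MeOH) then gives 17.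

Step 3. Hydride may attack at sulfur instead of carbon, freeing an alkoxide that closes onto the neighbouring mesylate to a bicyclic tetrahydrofuran. The C8 hydrocarbon may also be lost by evaporation during solvent removal.

The fallback sets out from 3 and returns at 4. Finkelstein exchange (NaI, acetone, reflux) should give (4R,5R)-4,5-bis(iodomethyl)cyclohex-1-ene F6, which cannot form an alkoxide. Radical-chain deiodination with Bu3SnH and catalytic AIBN, run neat or in a high-boiling solvent at 80 °C, then lets 4 be distilled straight out of the tin residue without any solvent evaporation.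

**Further compounds**

F1 | step 8 | (2S,3S)-1,4-diiodo-2,3-dimethylbutane | IC[C@@H](C)[C@H](C)CI
F2 | step 8 | [(2S,3S)-2,3-dimethylbutane-1,4-diyl]bis(iodozinc) | I[Zn]C[C@@H](C)[C@H](C)C[Zn]I
F3 | step 10 | 4-[(2R,3R)-4-(4-benzyloxy-3,5-dimethoxyphenyl)-2,3-dimethylbutyl]-2,6-dimethoxyphenol | COc1cc(C[C@@H](C)[C@H](C)Cc2cc(OC)c(OCc3ccccc3)c(OC)c2)cc(OC)c1O
F4 | step 10 | 5-[(2R,3R)-4-(4-benzyloxy-3,5-dimethoxyphenyl)-2,3-dimethylbutyl]-3-methoxycyclohexa-3,5-diene-1,2-dione | COC1=CC(C[C@@H](C)[C@H](C)Cc2cc(OC)c(OCc3ccccc3)c(OC)c2)=CC(=O)C1=O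
F5 | step 10 | 5-[(2R,3R)-4-(4-benzyloxy-3,5-dimethoxyphenyl)-2,3-dimethylbutyl]-3-methoxybenzene-1,2-diol | COc1cc(C[C@@H](C)[C@H](C)Cc2cc(OC)c(OCc3ccccc3)c(OC)c2)cc(O)c1O
F6 | step 3 | (4R,5R)-4,5-bis(iodomethyl)cyclohex-1-ene | C1=CC[C@@H](CI)[C@H](CI)C1
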